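**The questions.** I had 3 questions to answer about two flasks that differ in their charge of coupling partner.

- maple: starting material 34 mM; coupling partner 100 mM; initiator 0.85 mM; time 6.0 min
- larch: starting material 34 mM; coupling partner 68.0 mM; initiator 0.85 mM; time 6.0 min

    initiator → 2 initiating radical (k1 = 2.9 × 10⁻⁴ s⁻¹)
    starting material + initiating radical → capped initiator + first chain carrier (k2 = 2.0 × 10⁷ M⁻¹ s⁻¹)
    coupling partner + first chain carrier → target + second chain carrier (k3 = 2.7 × 10⁵ M⁻¹ s⁻¹)
    starting material + second chain carrier → released group + first chain carrier (k4 = 2.6 × 10⁵ M⁻¹ s⁻¹)
    first chain carrier → ended carrier (k5 = 100 s⁻¹)
    2 first chain carrier → ended chains A (k6 = 6.4 × 10⁷ M⁻¹ s⁻¹)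
    2 second chain carrier → ended chains B (k7 = 8.6 × 10⁸ M⁻¹ s⁻¹)
    coupling partner + released group ⇌ idle adduct, settled at all times (K8 = 31 M⁻¹)

- in percentages every species weighs as the starting material in it: one ended chains A counts as two
- for released group the idle adduct is counted in
- a doubled species enters its step squared and goes two at a time
- run time (maple): 6.0 min

- part of the starting material that has reacted at the end, maple
- part of the starting material that has reacted at the end, larch
- what raising the concentration of coupling partner from its lowest to its highest value here does to the part of the starting material that has reacted (changes below 5 percentage points count as none) (it rises / no change / it falls)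

**What stands still.** I looked for what stayed nearly constant. The initiator's half-life of 39.8 min was longer than the run, so I froze the supply of radicals at 0.0296 mM min⁻¹. In maple, the first chain carrier met coupling partner at 27000 s⁻¹, far faster than it ended at 100 s⁻¹, so chains were long. The two propagation rates then matched, and c(first chain carrier) followed c(second chain carrier). I held the ratio of starting material to coupling partner at its charged value.

**First way.** I took mutual ending of the second chain carrier as the sole exit, so that it balanced the supply. This gave c(second chain carrier) = 1.69 × 10⁻⁵ mM and, for maple, a reacted part below 79.5%. Coupling partner does not enter this number.

**Second way.** I added the first-order ending of the first chain carrier, which in maple costs 32.7 s⁻¹ per unit of c(second chain carrier). The balance became a quadratic, with root 9.90 × 10⁻⁶ mM. Multiplying by the rate constant of the step on starting material gave 0.155 min⁻¹, the pseudo-first-order constant of starting material, the turnover constant.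

**Which cheats.** The two ways part. At this level the first-order exit carried 0.0195 mM min⁻¹, more than the 0.0101 mM min⁻¹ of the mutual exit, so the first way cheats and serves as a ceiling. I committed, for maple, to 60.4%. For larch the same quadratic gave 0.124 min⁻¹, hence 52.6%. The gap between the two exceeds the margin of 5 percentage points, so my answer was: it rises.

**The forecast.** The forecast gave 64% for maple and 54% for larch, above my figures, with the trend it rises, holding that “more coupling partner favours productive propagation over first-order loss of the first carrier”.

**The result.** The simulation gave 63.2% for maple and 53.4% for larch: it rises, by 9.8 points.

**The exit.** The difference in charge of coupling partner is the main reason for the gap between maple and larch, and the first-order ending of the first chain carrier is a part of that reason: without that step maple gives 78.8% and larch 78.7%, and the rise is gone. For the neighbour of maple charged with 40 mM of coupling partner, the same quadratic gives a turnover constant of 0.0844 min⁻¹, lower than maple's 0.155 min⁻¹, and so a reckoned reacted part of 39.7%. That neighbour reached 37.0%.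

(The numbers belong to no real substance; the run is a simulation.)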